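**Retrosynthetic overview**

1. Target ⇐ late C1=C2 epoxidation, 8‑O‑angeloylation and 1,3‑anti reduction at C8 ⇐ ten‑membered (1Z,4Z)‑10‑hydroxy‑3,8‑dione 22 ⇐ β‑scission of the C8 alkoxy radical of tricycle 20, which cuts a temporary C3–C8 bond.
2. Tricycle ⇐ intramolecular furan Diels–Alder reaction of 13, which closes the oxanorbornene through the C9–C10 bond (CH2 to C(OH)Me) and makes the temporary C3–C8 bond at the same time.
3. Enabling feature: the C10(O)(Me)–C1–C2–C3(=O) epoxy‑ketone/carbinol array is a masked 2‑methylfuran‑2,5‑diyl (O bridging C10 and C3), and O‑8 makes C8=C9 the enol ether of a methyl ketone. Because C3 and C8 both carry oxygen, a C3–C8 bond can be made and later cut oxidatively; both Z alkenes (C1=C2, C4=C5) sit in small rings of the tricycle.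
4. 13 ⇐ Evans syn‑aldol/lactonisation of succinate imide 8 with (Z)‑enal 5. C6 is carried as its epimer (trans‑lactone, which steers the cycloaddition face) and inverted afterwards by Mitsunobu lactonisation.
5. Ring order: furan (bought) → γ‑lactone → cyclohexene ring 1 plus oxanorbornene (key step) → lactone re‑closed with inversion → ten‑membered ring by fragmentation → epoxide.

Key step: step 9

Remark: positions are numbered as in a germacran‑6,12‑olide (C6 lactone carbinol, C8 angeloyloxy carbon, C10 carbinol, C1–C2 epoxide, C3 ketone, C4=C5 alkene, C11–C13 lactone methylene unit, C14/C15 methyls on C10/C4); this numbering is an assumption used only to name positions.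

**Route**

Step 1
Reactants: 1 but-2-yn-1-ol
Product: 2 (Z)-3-iodobut-2-en-1-ol
Conditions: NaAlH2(OCH2CH2OMe)2, THF, 0 °C to rt; then I2, −78 °C
Reagents that add atoms: iodine, II
Why: Alkoxide‑directed trans‑hydroalumination of the propargylic alcohol places aluminium on C3 cis to the CH2O group, and iodinolysis with retention should give the (Z)‑vinyl iodide that fixes the later C4=C5 geometry.

Step 2
Reactants: 2 (Z)-3-iodobut-2-en-1-ol; 3 4,4,5,5-tetramethyl-2-(5-methylfuran-2-yl)-1,3,2-dioxaborolane
Product: 4 (Z)-3-(5-methylfuran-2-yl)but-2-en-1-ol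
Conditions: Pd(dppf)Cl2 (cat.), K2CO3, THF/H2O, 50 °C
Reagents that add atoms: none
Why: Suzuki–Miyaura coupling is stereoretentive at the vinyl iodide, so the furan should end cis to the CH2OH group.

Step 3
Reactants: 4 (Z)-3-(5-methylfuran-2-yl)but-2-en-1-ol
Product: 5 (Z)-3-(5-methylfuran-2-yl)but-2-enal
Conditions: MnO2, CH2Cl2, rt, used at once
Reagents that add atoms: none
Why: Allylic oxidation with MnO2 is neutral and mild enough that the (Z)‑enal should survive without isomerisation.

Step 4
Reactants: 6 (S)-4-benzyloxazolidin-2-one; 7 methyl 4-chloro-4-oxobutanoate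
Product: 8 methyl 4-[(S)-4-benzyl-2-oxooxazolidin-3-yl]-4-oxobutanoate
Conditions: n-BuLi, THF, −78 °C; then 7
Reagents that add atoms: none
Why: N‑acylation of the lithiated oxazolidinone with the acid chloride is a standard way to the Evans imide.

Step 5
Reactants: 8 methyl 4-[(S)-4-benzyl-2-oxooxazolidin-3-yl]-4-oxobutanoate; 5 (Z)-3-(5-methylfuran-2-yl)but-2-enal
Product: 10 (S)-4-benzyl-3-{(2R,3S)-2-[(Z)-2-(5-methylfuran-2-yl)prop-1-en-1-yl]-5-oxotetrahydrofuran-3-carbonyl}oxazolidin-2-one (trans-lactone), via aldol adduct 9 (not isolated)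
Conditions: Bu2BOTf, iPr2NEt, CH2Cl2, −78 to 0 °C; 5, −78 to 0 °C; MeOH/pH 7 buffer; SiO2
Reagents that add atoms: none
Why: Evans syn‑aldol reaction: the (Z)‑boron enolate reacts through a chair transition state on the face opposite the benzyl group, setting C7 (S) and C6 (R, the temporary epimer), and the aldolate oxygen should then close onto the γ‑ester to give the trans‑lactone.

Step 6
Reactants: 10 trans-lactone imide
Product: 11 S-ethyl (2R,3S)-2-[(Z)-2-(5-methylfuran-2-yl)prop-1-en-1-yl]-5-oxotetrahydrofuran-3-carbothioate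
Conditions: EtSH, n-BuLi, THF, 0 °C
Reagents that add atoms: ethanethiol, CCS
Why: Thiolate transacylation attacks the exocyclic imide carbonyl selectively and releases the auxiliary without touching C7.

Step 7
Reactants: 11 S-ethyl thioester
Product: 12 (4S,5R)-4-acetyl-5-[(Z)-2-(5-methylfuran-2-yl)prop-1-en-1-yl]dihydrofuran-2(3H)-one
Conditions: Me2CuLi (from MeLi and CuI), Et2O, −78 °C
Reagents that add atoms: lithium dimethylcuprate, [Li+].C[Cu-]C
Why: Cuprate acyl substitution of a thioester stops at the methyl ketone, and at −78 °C the lactone and its allylic C–O bond should be left alone; the trans‑lactone is the stable C7 epimer.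

Step 8
Reactants: 12 methyl ketone
Product: 13 (4S,5R)-5-[(Z)-2-(5-methylfuran-2-yl)prop-1-en-1-yl]-4-[1-(triethylsilyloxy)vinyl]dihydrofuran-2(3H)-one
Conditions: LiN(iPr)2, Et3SiCl (in situ quench), THF, −78 °C
Reagents that add atoms: chlorotriethylsilane, CC[Si](Cl)(CC)CC
Why: Kinetic deprotonation of the methyl ketone at the CH3 group and O‑silylation give the terminal silyl enol ether (C8=C9) and avoid the C7 enolate that could eliminate the lactone oxygen.

Step 9
Reactants: 13 furan-tethered silyl enol ether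
Product: 14 exo Diels–Alder adduct: (6R,7S,10R)-3,10-epoxy tricycle with new C3–C8 and C9–C10 bonds; 8-OSiEt3 anti to the oxygen bridge; H-7 syn to it; trans-6,12-lactone
Conditions: CH2Cl2 (dilute), 2,6-lutidine (trace), 15 kbar, 40 °C
Reagents that add atoms: none
Why: Proposed new method: a concerted, suprafacial intramolecular [4+2] cycloaddition in which the furan of 13 (C10=C1–C2=C3) is the diene and the tethered triethylsilyl enol ether (C8=C9) the 2π partner, so that the C9–C10 bond and the temporary C3–C8 bond form together; the pairing is electron‑rich with electron‑rich, so it is proposed to be driven by pressure (strongly negative activation and reaction volumes) and by preorganisation, and the adduct should not revert once the pressure is released because the barrier is high in both directions. The closest known reaction type is the high‑pressure intramolecular Diels–Alder reaction of furans with four‑atom‑tethered alkenes that carry no activating group, together with the known additions of furan to enol esters such as vinylene carbonate. Ring 1 (cyclohexene C3–C4=C5–C6–C7–C8) closes through C3–C8 in the type 1 mode (tether on the diene terminus) with the tether exo, and the 7‑oxanorbornene closes through C9–C10 as the bridged [4+2] ring. C10 is set by the furan face that is attacked: the trans‑lactone holds O‑6 and C‑11 equatorial on the half‑chair of ring 1, H‑7 is therefore axial, and the exo tether places the bridging oxygen cis to H‑7, which is the (10R) sense the target needs; C3 and C8 are set as a consequence but are temporary and disappear in step 14. The step needs facial selectivity and site selectivity for the furan 4π unit; the first is secured by the lactone‑locked chair‑like transition state, the second by the (Z)‑C4=C5 geometry, which lets only C8 reach C3 and keeps the 2‑vinylfuran diene out of reach of the enol ether.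

Step 10
Reactants: 14 exo Diels–Alder adduct
Product: 15 hydroxy acid of 14 (6R-OH; C12 carboxylic acid; 8-OSiEt3 kept)
Conditions: LiOH, THF/H2O, 0 °C; then 1 M H3PO4 to pH 4, 0 °C, extracted and used at once
Reagents that add atoms: lithium hydroxide, [Li+].[OH-]
Why: Saponification opens the strained trans‑fused lactone without touching a stereocentre, and that strain should slow re‑lactonisation enough for the hydroxy acid to be handled.

Step 11
Reactants: 15 hydroxy acid
Product: 16 cis-lactone tricycle (6S,7S,10R); 8-OSiEt3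
Conditions: PPh3, iPrO2CN=NCO2iPr, THF, 0 °C to rt
Reagents that add atoms: none
Why: Mitsunobu lactonisation: the carboxylate on the C7 arm displaces the activated C6 oxygen by SN2 from the opposite face (the SN2′ alternative would need a seven‑membered ring), which inverts C6 to (S) and gives the cis‑fused lactone of the target.

Step 12
Reactants: 16 cis-lactone tricycle
Product: 19 11(13)-methylene cis-lactone tricycle; 8-OSiEt3, via Mannich base 17 (not isolated), via ammonium iodide 18 (not isolated)
Conditions: LiN(iPr)2, THF, −78 °C; [CH2=NMe2]I, −78 °C to rt; MeI, MeOH; NaHCO3 (aq), CH2Cl2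
Reagents that add atoms: N,N-dimethylmethylideneammonium iodide, C=[N+](C)C.[I-]; iodomethane, CI
Why: Eschenmoser methylenation (lactone enolate Mannich reaction, quaternisation, E1cB elimination) is done here because the molecule has no ketone yet and no furan left to react with the acrylate.

Step 13
Reactants: 19 methylene lactone silyl ether
Product: 20 11(13)-methylene cis-lactone tricycle; 8-OH
Conditions: Bu4NF, AcOH, THF, 0 °C
Reagents that add atoms: none
Why: Buffered fluoride desilylation frees the tertiary C8 alcohol without base‑induced addition to the lactone methylene.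

Step 14
Reactants: 20 tertiary alcohol
Product: 22 (1Z,4Z,6S,7S,10R)-10-hydroxy-3,8-dioxogermacra-1,4,11(13)-trien-6,12-olide, via acetate ketal 21 (not isolated)
Conditions: PhI(OAc)2, I2, CH2Cl2, visible light, rt; then THF/H2O, pyridinium p-toluenesulfonate (cat.), 0 °C
Reagents that add atoms: (diacetoxyiodo)benzene, CC(=O)OI(OC(C)=O)c1ccccc1; water, O
Why: Hypoiodite (alkoxy‑radical) β‑fragmentation: the C8 alkoxy radical cleaves C3–C8, the only scission that relieves the oxanorbornene strain and gives a radical that is both α‑oxygenated and doubly allylic; iodine oxidises it to the oxocarbenium ion, acetate captures it (21), and mild hydrolysis unmasks the C3 ketone and the C10 carbinol, with both alkene geometries inherited from the small rings.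

Step 15
Reactants: 22 hydroxy dione
Product: 23 (1Z,4Z,6S,7R,8R,10R)-8,10-dihydroxy-3-oxogermacra-1,4,11(13)-trien-6,12-olide
Conditions: Me4NBH(OAc)3, MeCN/AcOH, −30 °C
Reagents that add atoms: none
Why: Evans–Saksena reduction: the C10 hydroxyl binds boron and delivers hydride to C8 through a six‑membered chair with ring carbons C7 and C1 equatorial, which should give the 1,3‑anti diol (8R) and leave the C3 dienone alone.

Step 16
Reactants: 23 diol; 24 (Z)-2-methylbut-2-enoic acid (angelic acid)
Product: 25 (1Z,4Z,6S,7R,8R,10R)-8-angeloyloxy-10-hydroxy-3-oxogermacra-1,4,11(13)-trien-6,12-olide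
Conditions: 2,4,6-Cl3C6H2COCl, Et3N, toluene, rt; then 23, 70 °C
Reagents that add atoms: none
Why: Yamaguchi‑type mixed‑anhydride esterification without a nucleophilic catalyst acylates the secondary C8 hydroxyl over the tertiary one and avoids angelate‑to‑tiglate isomerisation.

Step 17
Reactants: 25 angelate
Product: 26 (1S,2R,4Z,6S,7R,8R,10R)-8-angeloyloxy-1,2-epoxy-10-hydroxy-3-oxogermacra-4,11(13)-dien-6,12-olide (target)
Conditions: t-BuOOH, BnNMe3OH (cat.), THF, 0 °C
Reagents that add atoms: tert-butyl hydroperoxide, CC(C)(C)OO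
Why: Weitz–Scheffer epoxidation should pick the α‑unsubstituted C1=C2 enone over the α‑methyl C4=C5 enone; attack from the peripheral face (anti to C9, with the C10 hydroxyl near the enone plane) and ring closure faster than bond rotation in the ten‑membered ring should give the cis (1S,2R) epoxide.

**Compound list**

1 | but-2-yn-1-ol | CC#CCO | starting material
2 | (Z)-3-iodobut-2-en-1-ol | OC/C=C(/C)I | intermediate
3 | 4,4,5,5-tetramethyl-2-(5-methylfuran-2-yl)-1,3,2-dioxaborolane | Cc1ccc(o1)B1OC(C)(C)C(C)(C)O1 | starting material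
4 | (Z)-3-(5-methylfuran-2-yl)but-2-en-1-ol | OC/C=C(/C)c1ccc(C)o1 | intermediate
5 | (Z)-3-(5-methylfuran-2-yl)but-2-enal | O=C/C=C(/C)c1ccc(C)o1 | intermediate
6 | (S)-4-benzyloxazolidin-2-one | O=C1N[C@@H](Cc2ccccc2)CO1 | starting material
7 | methyl 4-chloro-4-oxobutanoate | COC(=O)CCC(Cl)=O | starting material
8 | methyl 4-[(S)-4-benzyl-2-oxooxazolidin-3-yl]-4-oxobutanoate | COC(=O)CCC(=O)N1[C@@H](Cc2ccccc2)COC1=O | intermediate
9 | methyl (3S,4R,5Z)-3-[(S)-4-benzyl-2-oxooxazolidine-3-carbonyl]-4-hydroxy-6-(5-methylfuran-2-yl)hept-5-enoate (syn-aldol adduct) | O=C(N1[C@@H](Cc2ccccc2)COC1=O)[C@@H](CC(=O)OC)[C@H](O)/C=C(/C)c1ccc(C)o1 | intermediate (not isolated)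
10 | (S)-4-benzyl-3-{(2R,3S)-2-[(Z)-2-(5-methylfuran-2-yl)prop-1-en-1-yl]-5-oxotetrahydrofuran-3-carbonyl}oxazolidin-2-one | O=C(N1[C@@H](Cc2ccccc2)COC1=O)[C@H]1CC(=O)O[C@@H]1/C=C(/C)c1ccc(C)o1 | intermediate
11 | S-ethyl (2R,3S)-2-[(Z)-2-(5-methylfuran-2-yl)prop-1-en-1-yl]-5-oxotetrahydrofuran-3-carbothioate | CCSC(=O)[C@H]1CC(=O)O[C@@H]1/C=C(/C)c1ccc(C)o1 | intermediate
12 | (4S,5R)-4-acetyl-5-[(Z)-2-(5-methylfuran-2-yl)prop-1-en-1-yl]dihydrofuran-2(3H)-one | CC(=O)[C@H]1CC(=O)O[C@@H]1/C=C(/C)c1ccc(C)o1 | intermediate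
13 | (4S,5R)-5-[(Z)-2-(5-methylfuran-2-yl)prop-1-en-1-yl]-4-[1-(triethylsilyloxy)vinyl]dihydrofuran-2(3H)-one | C=C(O[Si](CC)(CC)CC)[C@H]1CC(=O)O[C@@H]1/C=C(/C)c1ccc(C)o1 | intermediate
14 | exo Diels–Alder adduct: (6R,7S,10R)-3,10-epoxy tricycle with C3–C8 and C9–C10 bonds, 8-OSiEt3 anti to the oxygen bridge, H-7 syn to it, trans-6,12-lactone (temporary centres C3, C8 as in the SMILES) | C[C@]12C[C@]3(O[Si](CC)(CC)CC)[C@H]4CC(=O)O[C@@H]4C=C(C)[C@@]3(O1)C=C2 | intermediate
15 | hydroxy acid of 14: (6R)-6-hydroxy, C12 carboxylic acid, 8-OSiEt3 | C[C@]12C[C@]3(O[Si](CC)(CC)CC)[C@@H](CC(=O)O)[C@H](O)C=C(C)[C@@]3(O1)C=C2 | intermediate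
16 | cis-lactone tricycle (6S,7S,10R), 8-OSiEt3 | C[C@]12C[C@]3(O[Si](CC)(CC)CC)[C@H]4CC(=O)O[C@H]4C=C(C)[C@@]3(O1)C=C2 | intermediate
17 | 11-(dimethylaminomethyl) derivative of 16 (C11 epimers) | C[C@]12C[C@]3(O[Si](CC)(CC)CC)[C@H]4C(CN(C)C)C(=O)O[C@H]4C=C(C)[C@@]3(O1)C=C2 | intermediate (not isolated)
18 | trimethylammonium iodide of 17 | C[C@]12C[C@]3(O[Si](CC)(CC)CC)[C@H]4C(C[N+](C)(C)C)C(=O)O[C@H]4C=C(C)[C@@]3(O1)C=C2.[I-] | intermediate (not isolated)
19 | 11(13)-methylene cis-lactone tricycle, 8-OSiEt3 | C[C@]12C[C@]3(O[Si](CC)(CC)CC)[C@H]4C(=C)C(=O)O[C@H]4C=C(C)[C@@]3(O1)C=C2 | intermediate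
20 | 11(13)-methylene cis-lactone tricycle, 8-OH | C[C@]12C[C@]3(O)[C@H]4C(=C)C(=O)O[C@H]4C=C(C)[C@@]3(O1)C=C2 | intermediate
21 | (4Z,6S,7S,10R)-3-acetoxy-3,10-epoxy-8-oxogermacra-1,4,11(13)-trien-6,12-olide (C3 epimers) | C=C1C(=O)O[C@H]2/C=C(/C)C3(OC(C)=O)O[C@@](C)(C=C3)CC(=O)[C@@H]12 | intermediate (not isolated)
22 | (1Z,4Z,6S,7S,10R)-10-hydroxy-3,8-dioxogermacra-1,4,11(13)-trien-6,12-olide (in equilibrium with its 3,10-hemiketal) | C=C1C(=O)O[C@H]2/C=C(/C)C(=O)/C=C\[C@](C)(O)CC(=O)[C@@H]12 | intermediate
23 | (1Z,4Z,6S,7R,8R,10R)-8,10-dihydroxy-3-oxogermacra-1,4,11(13)-trien-6,12-olide | C=C1C(=O)O[C@H]2/C=C(/C)C(=O)/C=C\[C@](C)(O)C[C@@H](O)[C@@H]12 | intermediate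
24 | (Z)-2-methylbut-2-enoic acid (angelic acid) | C/C=C(/C)C(=O)O | starting material
25 | (1Z,4Z,6S,7R,8R,10R)-8-angeloyloxy-10-hydroxy-3-oxogermacra-1,4,11(13)-trien-6,12-olide | C=C1C(=O)O[C@H]2/C=C(/C)C(=O)/C=C\[C@](C)(O)C[C@@H](OC(=O)/C(C)=C\C)[C@@H]12 | intermediate
26 | (1S,2R,4Z,6S,7R,8R,10R)-8-angeloyloxy-1,2-epoxy-10-hydroxy-3-oxogermacra-4,11(13)-dien-6,12-olide | C=C1C(=O)O[C@H]2/C=C(/C)C(=O)[C@@H]3O[C@@H]3[C@](C)(O)C[C@@H](OC(=O)/C(C)=C\C)[C@@H]12 | target

**Step count and risks**

Total steps: 17. Longest linear sequence: 16 (steps 1–3 and 5–17, from but-2-yn-1-ol).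

Steps most likely to fail:

1. Step 9 (the labelled step). The electron‑rich enol ether may be too unreactive towards the electron‑rich furan even under pressure, or the furan may be attacked on the wrong face. The fallback uses an activated dienophile and known reactions; it sets out from ketone 12 and returns at 14. Kinetic enolisation of 12 (KN(SiMe3)2, PhNTf2) would give the enol triflate F1. Palladium‑catalysed reductive carbonylation (Pd(PPh3)4, CO, Bu3SnH) would give the 2‑substituted acrolein F2. A Lewis‑acid‑promoted intramolecular furan Diels–Alder reaction (MeAlCl2, CH2Cl2, −78 °C) should give the C8 aldehyde adduct F3 with the same exo tether. Baeyer–Villiger oxidation with retention (H2O2, (PhSe)2 cat.) would give the formate F4, methanolysis (KHCO3, MeOH) the tertiary alcohol F5, and silylation (Et3SiOTf, 2,6‑lutidine) would give 14.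

2. Step 14. The hypoiodite may add to the trisubstituted or the exocyclic alkene, or the allylic cation may be captured at the wrong terminus. The fallback is a two‑electron route; it sets out from alcohol 20 and returns at 22. Acid‑catalysed hydrolytic opening of the oxygen bridge at the doubly allylic C3 (HClO4 cat., THF/H2O, 0 °C) would give the triol F6. Criegee cleavage of its ditertiary C3/C8 glycol with Pb(OAc)4 should give 22 directly.

3. Step 17. The peroxide anion may add to the lactone methylene, or the cis geometry may be lost by rotation in the peroxy enolate. The fallback masks the acrylate; it sets out from 25 and returns at 26. Conjugate addition of Me2NH would give the amine adduct F7. Epoxidation under the conditions of step 17 would give the epoxy amine F8. Quaternisation and elimination (MeI; NaHCO3) would restore the methylene and give 26.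

**Further compounds**

F1 | step 9 | (4S,5R)-5-[(Z)-2-(5-methylfuran-2-yl)prop-1-en-1-yl]-4-[1-(trifluoromethylsulfonyloxy)vinyl]dihydrofuran-2(3H)-one (enol triflate) | C=C(OS(=O)(=O)C(F)(F)F)[C@H]1CC(=O)O[C@@H]1/C=C(/C)c1ccc(C)o1
F2 | step 9 | 2-{(2R,3R)-2-[(Z)-2-(5-methylfuran-2-yl)prop-1-en-1-yl]-5-oxotetrahydrofuran-3-yl}acrylaldehyde (2-substituted acrolein) | C=C(C=O)[C@H]1CC(=O)O[C@@H]1/C=C(/C)c1ccc(C)o1
F3 | step 9 | C8 aldehyde adduct (tricycle as 14 with CHO in place of OSiEt3) | C[C@]12C[C@]3(C=O)[C@H]4CC(=O)O[C@@H]4C=C(C)[C@@]3(O1)C=C2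
F4 | step 9 | C8 formate (tricycle as 14 with OCHO in place of OSiEt3) | C[C@]12C[C@]3(OC=O)[C@H]4CC(=O)O[C@@H]4C=C(C)[C@@]3(O1)C=C2
F5 | step 9 | C8 tertiary alcohol with trans-lactone (tricycle as 14 with OH in place of OSiEt3) | C[C@]12C[C@]3(O)[C@H]4CC(=O)O[C@@H]4C=C(C)[C@@]3(O1)C=C2
F6 | step 14 | 3,8,10-triol from opening of the oxygen bridge of 20 (C3 epimers) | C[C@@]1(O)C[C@]2(O)[C@H]3C(=C)C(=O)O[C@H]3C=C(C)C2(O)C=C1
F7 | step 17 | 13-(dimethylamino) adduct of 25 (C11 epimers) | CN(C)CC1C(=O)O[C@H]2/C=C(/C)C(=O)/C=C\[C@](C)(O)C[C@@H](OC(=O)/C(C)=C\C)[C@@H]12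
F8 | step 17 | 13-(dimethylamino) adduct of 26 (C11 epimers) | CN(C)CC1C(=O)O[C@H]2/C=C(/C)C(=O)[C@@H]3O[C@@H]3[C@](C)(O)C[C@@H](OC(=O)/C(C)=C\C)[C@@H]12
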